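An exact hand integration of these coupled steps cannot be done, yet you asked for a quick number.

    free monomer + monomer in chains → side product (k1 = 2.5 × 10⁻⁵ L mol⁻¹ s⁻¹, Ea1 = 65.0 kJ mol⁻¹)
    free monomer + initiator → living end + monomer in chains (k2 = 1.6 × 10⁻⁵ L mol⁻¹ s⁻¹, Ea2 = 86.0 kJ mol⁻¹)
    solid monomer ⇌ free monomer, rate k3*(cs3 - [free monomer]) while solid is left; crystals form when [free monomer] > cs3 (cs3 = 0.30 M, k3 = 5.6 × 10⁻⁵ s⁻¹)
    free monomer + living end → monomer in chains + living end, rate k4*[living end]*[free monomer] (k4 = 1.7 × 10⁻⁴ L mol⁻¹ s⁻¹, Ea4 = 69.0 kJ mol⁻¹)
    (constants at 40 °C)

| setting | midnight | spring | winter |
|---|---|---|---|
| solid monomer | 2.0 M | 2.0 M | 2.0 M |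
| initiator | 110 mM | 110 mM | 110 mM |
| temperature | 10 °C | 25 °C | 40 °C |
| time | 30 h | 30 h | 30 h |

- in percentages every species weighs as the solid monomer in it: one side product counts as two
- as a solid, counted per litre of solution: solid monomer
- the list of constants is for 40 °C, to be carried to other temperatures by the activation energies
- at the start none of the solid monomer is in solution

- the flask that comes out highest in share of monomer in chains in all that became monomer in chains or side product, or "all alike" when all lie within 1.5 percentage points (midnight / spring / winter / all alike)
- share of monomer in chains in all that became monomer in chains or side product, midnight
- share of monomer in chains in all that became monomer in chains or side product, spring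
- share of monomer in chains in all that became monomer in chains or side product, winter

What you can do instead is freeze one thing. Solid monomer is charged at 2.0 M, more than the solubility of 0.30 M, so free monomer climbs towards that solubility with a lag of 4.96 h, shorter than the run of 30 h, and I take it to stay there. Each reaction step then runs pseudo-first-order, and the clock that matters is not time. Solubility times run time less the lag gives D = 451 M·min, the monomer dose, which is free monomer summed over the run. Dissolving carries no activation energy, so midnight, spring and winter share this D.

Now multiply D by the rate constant of the side reaction, carried to the flask's temperature, and call the result s, the attacks a chain has suffered. Multiply it by the growth constant and call the result g, the additions per living end. Chains pile up first by starting and then by growth, and side product follows them one stage behind. Setting aside initiator used up and chains already lost, side product counted double over chains comes to ρ = s(1 + g/3)/(1 + g/2), and the share is 1/(1 + ρ). The initiator charge cancels in this ratio.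

Midnight has s = 0.0480 and g = 0.277, so its share is 95.6%. Spring has s = 0.193 and g = 1.21, giving 85.6%. Winter has s = 0.676 and g = 4.60, giving 65.8%. My pick for the highest share is therefore midnight.

The forecast gave 95.6%, 85% and 66% for midnight, spring and winter and chose midnight, holding that “the outcome depends on how much chain has built up for the side reaction to attack”.

The simulation gives 95.6% for midnight, 85.2% for spring and 65.0% for winter, highest at midnight. Now take winter read at 3.0 d. The temperature stays, so its constants stay, and the dose rises to 1210 M·min. That makes s = 1.81 and g = 12.3, and the share reckons to 43.6%. The simulated winter flask at that reading gives 42.0%, with 14.4% of the solid monomer charged in chains and 19.9% in side product.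

The numbers of this flask stand for no real mixture; no experiment stands behind them.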